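## Retrosynthetic overview

- **Feature:** in ring A (C1, O2, C3, C4, C5, C9) the acyl-acetal carbon C1 and the enol-ether carbon C3 are joined only through O2. Removing O2 and bonding C1 to C3 turns the labile dihydropyran into a cyclopentene, so rings A and B map onto a cis-bicyclo[3.3.0]octene fused at C5–C9.
- **Late disconnections:** C11 (a C4 aldehyde from Vilsmeier formylation, reduced in the last step), the C10 p-coumarate and the C1 (S)-3-methylpentanoate.
- **Key disconnection:** C1–O2 and C3–O2. These bonds are made by ozonolysis of the C1=C3 alkene of the protected diquinene, followed by reclosure of the 1,5-dialdehyde through oxygen to the 11-nor lactol.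
- **Ring B substituents, set on the all-carbon skeleton:** C10 by carbonylation of the C8 enol triflate, 7β-O by convex epoxidation, and 8α-O by a tethered carbamate opening with inversion at C8.
- **Ring order:** ring B and the carbocyclic stand-in for ring A form together by transannular C–H insertion of lithiated cyclooctadiene monoepoxide (lipase resolution). Ring A is the last ring to be closed.

Key step: step 14

Convention: iridoid numbering (C1, O2, C3, C4, C5, C6, C7, C8, C9, C10 on C8, C11 on C4) is used for all bicyclic compounds, carbocyclic ones included. β is the face of H-5 and H-9 (the convex face) and α is the concave face.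

Assumption: the lipase is taken to follow the Kazlauskas rule for this endo alcohol; should it show the opposite preference, the recovered alcohol is the one oxidised and step 4 is dropped.

## Route

Step 1
Reactants: 1 cycloocta-1,3-diene
Product: 2 rac-cis-3,4-epoxycyclooctene (9-oxabicyclo[6.1.0]non-2-ene)
Conditions: mCPBA (1.0 equiv), CH2Cl2, 0 °C
Reagents that add atoms: 3-chloroperbenzoic acid, O=C(OO)c1cccc(Cl)c1
Why: Prilezhaev epoxidation with one equivalent of peracid should stop at the monoepoxide because the remaining alkene of the vinyl epoxide is deactivated, and syn addition to the Z-alkene gives the cis-epoxide as a racemate.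

Step 2
Reactants: 2 rac-cis-3,4-epoxycyclooctene
Product: 4 rac-endo-cis-bicyclo[3.3.0]oct-7-en-2-ol, via α-lithiated epoxide 3 (not isolated)
Conditions: LiNEt2 (from Et2NH, n-BuLi; 2.5 equiv), Et2O, reflux
Reagents that add atoms: none
Why: Base-induced transannular rearrangement of a medium-ring epoxide: the amide removes the allylic epoxide proton at C9 and carbenoid 3 inserts into the C5–H bond across the ring, which forms C5–C9 and both five-membered rings at once, allows only the cis fusion, and leaves the untouched C8–O bond on the concave face.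

Step 3
Reactants: 4 rac-endo-cis-bicyclo[3.3.0]oct-7-en-2-ol
Product: 5 (1R,2R,5R)-endo-cis-bicyclo[3.3.0]oct-7-en-2-yl acetate
Conditions: Burkholderia cepacia lipase (Amano PS), vinyl acetate, MTBE, 30 °C, stopped near half conversion
Reagents that add atoms: vinyl acetate, C=COC(C)=O
Why: Lipase-catalysed kinetic resolution by irreversible transesterification, in which by the Kazlauskas rule the (2R)-alcohol (larger carbinol substituent = ring-fusion carbon C9) should be acylated faster, fixing the absolute configuration at C5 and C9 for the whole route.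

Step 4
Reactants: 5 (1R,2R,5R)-acetate
Product: 6 (1R,2R,5R)-endo-cis-bicyclo[3.3.0]oct-7-en-2-ol
Conditions: K2CO3 (0.2 equiv), MeOH, rt
Reagents that add atoms: none
Why: Base-catalysed transesterification (Zemplén-type methanolysis) frees the alcohol without touching a stereocentre.

Step 5
Reactants: 6 (1R,2R,5R)-alcohol
Product: 7 (1R,5R)-cis-bicyclo[3.3.0]oct-7-en-2-one (C8 ketone, C1=C3 alkene, H-5 and H-9 β)
Conditions: Dess–Martin periodinane, CH2Cl2, 0 °C to rt
Reagents that add atoms: none
Why: Dess–Martin oxidation runs under near-neutral conditions, so the β,γ-unsaturated ketone should not slip into conjugation, and C9 cannot epimerise because a trans-fused diquinane is prohibitively strained.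

Step 6
Reactants: 7 ketone
Product: 9 C7=C8 enol triflate (cis-bicyclo[3.3.0]octa-2,7-dien-2-yl trifluoromethanesulfonate), via lithium enolate 8 (not isolated)
Conditions: LiN(i-Pr)2 (1.1 equiv), THF, −78 °C (ketone added to base); then PhNTf2, −78 to 0 °C
Reagents that add atoms: N-phenylbis(trifluoromethanesulfonimide), O=S(=O)(C(F)(F)F)N(c1ccccc1)S(=O)(=O)C(F)(F)F
Why: Kinetic enolate formation followed by O-sulfonylation, in which the hindered amide should take the exposed C7 methylene proton rather than the tertiary ring-fusion H-9 (whose loss would put a double bond at the ring fusion), while inverse addition at low temperature suppresses enolate equilibration.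

Step 7
Reactants: 9 enol triflate
Product: 10 methyl cis-bicyclo[3.3.0]octa-2,7-diene-2-carboxylate (C10 ester on C8, C7=C8)
Conditions: Pd(OAc)2 (5 mol %), PPh3 (10 mol %), CO (1 atm), MeOH, Et3N, DMF, rt
Reagents that add atoms: carbon monoxide, [C-]#[O+]; methanol, CO
Why: Palladium-catalysed alkoxycarbonylation of an enol triflate (oxidative addition to zerovalent palladium, CO insertion, methanolysis of the acylpalladium species) installs C10 on C8 under conditions too mild to move either alkene.

Step 8
Reactants: 10 methyl ester
Product: 11 allylic alcohol (cis-bicyclo[3.3.0]octa-2,7-dien-2-yl)methanol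
Conditions: i-Bu2AlH (2.5 equiv), CH2Cl2, −78 °C
Reagents that add atoms: none
Why: 1,2-Reduction of the α,β-unsaturated ester with a dialkylaluminium hydride gives the allylic alcohol and leaves both alkenes alone.

Step 9
Reactants: 11 allylic alcohol
Product: 12 7β,8β-epoxy alcohol (epoxide oxygen on the convex face, C10 carbinol on C8 pointing α)
Conditions: VO(acac)2 (2 mol %), t-BuOOH, CH2Cl2, 0 °C
Reagents that add atoms: tert-butyl hydroperoxide, CC(C)(C)OO
Why: Hydroxyl-directed vanadium-catalysed epoxidation selects the allylic-alcohol alkene over the isolated C1=C3 alkene, and because the C10 carbinol lies in the alkene plane the fold of the diquinane decides the face, so oxygen should arrive on the convex β face and set C7 (final) and C8 (to be inverted).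

Step 10
Reactants: 12 epoxy alcohol
Product: 13 N-phenylcarbamate of 12 at O10
Conditions: PhNCO, pyridine, CH2Cl2, rt
Reagents that add atoms: phenyl isocyanate, O=C=Nc1ccccc1
Why: Addition of the primary alcohol to an isocyanate (urethane formation) places an internal oxygen nucleophile within reach of C8.

Step 11
Reactants: 13 epoxy urethane
Product: 15 8α,10-cyclic carbonate with free 7β-OH, via iminocarbonate 14 (not isolated)
Conditions: BF3·OEt2 (1.1 equiv), Et2O, −20 °C; then 1 M H2SO4, rt
Reagents that add atoms: water, O
Why: Lewis-acid-promoted intramolecular opening of a 2,3-epoxy alcohol urethane, in which the carbamate carbonyl oxygen attacks 5-exo at tertiary C8 (the epoxide carbon best able to carry positive charge) from the concave face opposite the leaving oxygen, so that C8 is inverted (8α-O, C10 β) while the C7–O bond is kept, and acid hydrolysis of 14 gives the carbonate.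

Step 12
Reactants: 15 cyclic carbonate
Product: 16 7β,8α,10-triol
Conditions: K2CO3 (0.2 equiv), MeOH, rt
Reagents that add atoms: none
Why: Base-catalysed methanolysis of the cyclic carbonate releases the triol with the trans C7,C8 diol in place.

Step 13
Reactants: 16 triol
Product: 18 7,10-O-(di-tert-butylsilylene)-8-O-triethylsilyl diquinene, via silylene 17 (not isolated)
Conditions: t-Bu2Si(OTf)2 (1.05 equiv), 2,6-lutidine, CH2Cl2, 0 °C; then Et3SiOTf, 0 °C to rt
Reagents that add atoms: di-tert-butylsilyl bis(trifluoromethanesulfonate), CC(C)(C)[Si](OS(=O)(=O)C(F)(F)F)(OS(=O)(=O)C(F)(F)F)C(C)(C)C; triethylsilyl trifluoromethanesulfonate, CC[Si](CC)(CC)OS(=O)(=O)C(F)(F)F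
Why: Silylation with silyl triflates, in which the bis-triflate should bridge the cis-disposed 7β-OH and 10-OH as a six-membered silylene rather than form a five-membered ring through the tertiary 8-OH, which is then capped by the monofunctional triflate.

Step 14
Reactants: 18 protected diquinene
Product: 22 11-nor-iridoid lactol (1β-OH; C3=C4 enol ether; 7,10-O-silylene; 8-O-triethylsilyl), via secondary ozonide 19 (not isolated), via dialdehyde 20 (not isolated), via cyclic bis-hemiacetal 21 (not isolated)
Conditions: O3, CH2Cl2, −78 °C; Me2S, −78 °C to rt; then pyridinium p-toluenesulfonate (10 mol %), H2O (1 equiv), toluene, 40 °C, then 4 Å MS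
Reagents that add atoms: ozone, [O-][O+]=O; water, O
Why: Ozone adds to the only alkene (C1=C3) by 1,3-dipolar cycloaddition and cycloreversion–recombination gives ozonide 19, which Me2S reduces to the cis-1,2-disubstituted cyclopentane dialdehyde 20; the closest known reaction type is the ozonolytic cleavage of bicyclo[3.3.0]octenes to 1,5-dialdehydes that fold up to iridoid enol lactols. Under the mild acid the unhindered C3 aldehyde is hydrated and one of its hydroxyls adds to the C1 carbonyl in a 6-exo-trig closure, which makes C3–O2 and O2–C1 and closes ring A as bis-hemiacetal 21. Ionisation of the C3 hydroxyl to the O2-stabilised oxocarbenium ion and loss of a C4 proton then give the C3=C4 enol ether, so that the water taken up is returned and 20 is in sum isomerised to 22. C1 is the only new stereocentre and is under thermodynamic control, because the lactol epimers interconvert through the open form: the hydroxyl should settle on the convex β face, trans to the fully substituted C8 on the neighbouring C9. The step needs the enol ether to form toward C4 and the lactol at C1, which the substrate secures since C4 is a free methylene whereas a C1=C9 enol ether would require removal of the hindered tertiary H-9 and a ring-fusion double bond next to C8; the C8 triethylsilyl ether excludes a C3–O–C8 bridge and the silylene keeps O7 and O10 out of the acetal chemistry. C5, C7, C8 and C9 are not involved, and running the closure directly on the crude dialdehyde under near-neutral conditions should keep C9 from epimerising.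

Step 15
Reactants: 22 lactol; 23 (S)-3-methylpentanoic acid
Product: 24 1β-O-[(S)-3-methylpentanoyl] 11-nor-iridoid
Conditions: DCC, 4-(dimethylamino)pyridine (10 mol %), CH2Cl2, 0 °C
Reagents that add atoms: none
Why: Steglich esterification of the hemiacetal hydroxyl, in which acyl transfer to the exposed β-lactol (trans to C8) fixes C1, and because the lactol epimers and any open form interconvert under the conditions the material should be funnelled into the one acyl acetal.

Step 16
Reactants: 24 C1 ester
Product: 26 C4-formyl enol ether (C11 aldehyde), via vinylogous iminium chloride 25 (not isolated)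
Conditions: (chloromethylene)dimethyliminium chloride (1.5 equiv), CH2Cl2–DMF, 0 °C to rt; then aq. NaHCO3, 0 °C
Reagents that add atoms: (chloromethylene)dimethyliminium chloride, C[N+](C)=CCl.[Cl-]; water, O
Why: Vilsmeier–Haack formylation of a cyclic enol ether, as known for glycals and for 1-O-acyl iridoid enol ethers, in which the chloroiminium ion attacks nucleophilic C4, loss of H-4 restores the enol ether as salt 25, and mild basic hydrolysis gives the β-alkoxyacrolein, which also deactivates ring A towards acid for the following steps.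

Step 17
Reactants: 26 C4 aldehyde
Product: 27 7β,10-diol (8-O-triethylsilyl, C4 aldehyde and C1 ester retained)
Conditions: HF·pyridine, pyridine, THF, 0 °C
Reagents that add atoms: none
Why: Fluoride-mediated desilylation, in which the dialkoxysilane of the silylene should be attacked by buffered HF much faster than the hindered tertiary triethylsilyl ether (the selectivity used in nucleoside chemistry), while the vinylogous formate ester and the acyl acetal tolerate the buffered medium.

Step 18
Reactants: 28 p-coumaric acid
Product: 30 (E)-4-(tert-butyldimethylsilyloxy)cinnamic acid, via bis-silyl derivative 29 (not isolated)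
Conditions: TBSCl (2.2 equiv), imidazole, DMF, rt; then AcOH–THF–H2O, rt
Reagents that add atoms: tert-butyldimethylsilyl chloride, CC(C)(C)[Si](C)(C)Cl
Why: Exhaustive silylation followed by selective hydrolysis of the far more labile silyl ester leaves the phenol masked and the acid free.

Step 19
Reactants: 27 diol; 30 silyl-protected coumaric acid
Product: 31 C10 (E)-4-(tert-butyldimethylsilyloxy)cinnamate
Conditions: 30 (1.0 equiv), DCC, 4-(dimethylamino)pyridine (10 mol %), CH2Cl2, −10 °C to rt
Reagents that add atoms: none
Why: Steglich esterification with one equivalent of acid should discriminate the primary C10 hydroxyl from the secondary C7 hydroxyl flanked by quaternary C8, while the tertiary oxygen is still silylated.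

Step 20
Reactants: 31 bis-silyl ester
Product: 32 11-oxo analogue of the target (free 7β-OH, 8α-OH and phenol; C4 aldehyde)
Conditions: HF·pyridine, pyridine, THF, 0 °C to rt
Reagents that add atoms: none
Why: Fluoride-mediated cleavage of the aryl and tertiary alkyl silyl ethers is done while ring A is still the acid-tolerant vinylogous ester, so that the sensitive C11 allylic alcohol never meets HF.

Step 21
Reactants: 32 aldehyde
Product: 33 CNP0241834.1, (1S,4aS,6S,7R,7aS) in cyclopenta[c]pyran numbering
Conditions: NaBH4, CeCl3·7H2O, MeOH–THF, −40 °C; pH 7 buffer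
Reagents that add atoms: none
Why: Luche reduction should deliver hydride 1,2 to the C4 aldehyde only, since the cinnamate, the acyl acetal and the enol ether are inert to NaBH4–CeCl3 at low temperature, and no stereocentre is created.

## Compound list

1 | cycloocta-1,3-diene | C1=CC=CCCCC1 | starting material
2 | rac-cis-3,4-epoxycyclooctene (one enantiomer drawn) | C1=C[C@@H]2O[C@@H]2CCCC1 | intermediate
3 | α-lithiated epoxide, lithium on the allylic epoxide carbon (racemic) | C1=C[C@]2([Li])O[C@@H]2CCCC1 | intermediate (not isolated)
4 | rac-endo-cis-bicyclo[3.3.0]oct-7-en-2-ol (one enantiomer drawn) | C1=CC[C@H]2CC[C@@H](O)[C@@H]12 | intermediate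
5 | (1R,2R,5R)-endo-cis-bicyclo[3.3.0]oct-7-en-2-yl acetate | C1=CC[C@H]2CC[C@@H](OC(C)=O)[C@@H]12 | intermediate
6 | (1R,2R,5R)-endo-cis-bicyclo[3.3.0]oct-7-en-2-ol | C1=CC[C@H]2CC[C@@H](O)[C@@H]12 | intermediate
7 | (1R,5R)-cis-bicyclo[3.3.0]oct-7-en-2-one | C1=CC[C@H]2CCC(=O)[C@@H]12 | intermediate
8 | lithium C7=C8 enolate of 7 | C1=CC[C@H]2CC=C([O-])[C@@H]12.[Li+] | intermediate (not isolated)
9 | C7=C8 enol triflate, H-5 and H-9 β | C1=CC[C@H]2CC=C(OS(=O)(=O)C(F)(F)F)[C@@H]12 | intermediate
10 | methyl cis-bicyclo[3.3.0]octa-2,7-diene-2-carboxylate, H-5 and H-9 β | C1=CC[C@H]2CC=C(C(=O)OC)[C@@H]12 | intermediate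
11 | (cis-bicyclo[3.3.0]octa-2,7-dien-2-yl)methanol, H-5 and H-9 β | C1=CC[C@H]2CC=C(CO)[C@@H]12 | intermediate
12 | 7β,8β-epoxy alcohol | C1=CC[C@H]2C[C@@H]3O[C@]3(CO)[C@@H]12 | intermediate
13 | 10-O-(N-phenylcarbamoyl) 7β,8β-epoxide | C1=CC[C@H]2C[C@@H]3O[C@]3(COC(=O)Nc4ccccc4)[C@@H]12 | intermediate
14 | 8α,10-(N-phenylimino)carbonate, 7β-OH | C1=CC[C@H]2C[C@H](O)[C@]3(COC(=Nc4ccccc4)O3)[C@@H]12 | intermediate (not isolated)
15 | 8α,10-cyclic carbonate, 7β-OH | C1=CC[C@H]2C[C@H](O)[C@]3(COC(=O)O3)[C@@H]12 | intermediate
16 | 7β,8α,10-triol | C1=CC[C@H]2C[C@H](O)[C@](O)(CO)[C@@H]12 | intermediate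
17 | 7,10-O-(di-tert-butylsilylene) 8α-ol | C1=CC[C@H]2C[C@@H]3O[Si](C(C)(C)C)(C(C)(C)C)OC[C@]3(O)[C@@H]12 | intermediate (not isolated)
18 | 7,10-O-(di-tert-butylsilylene)-8-O-triethylsilyl cis-bicyclo[3.3.0]octene (key-step precursor) | C1=CC[C@H]2C[C@@H]3O[Si](C(C)(C)C)(C(C)(C)C)OC[C@]3(O[Si](CC)(CC)CC)[C@@H]12 | intermediate
19 | secondary ozonide across C1 and C3 (configuration at C1 and C3 not defined) | O1OC2OC1C[C@H]1C[C@@H]3O[Si](C(C)(C)C)(C(C)(C)C)OC[C@]3(O[Si](CC)(CC)CC)[C@@H]21 | intermediate (not isolated)
20 | C1,C3-dialdehyde | O=CC[C@H]1C[C@@H]2O[Si](C(C)(C)C)(C(C)(C)C)OC[C@]2(O[Si](CC)(CC)CC)[C@H]1C=O | intermediate (not isolated)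
21 | cyclic 1,3-bis-hemiacetal (C3 epimers) | O[C@@H]1OC(O)C[C@H]2C[C@@H]3O[Si](C(C)(C)C)(C(C)(C)C)OC[C@]3(O[Si](CC)(CC)CC)[C@@H]12 | intermediate (not isolated)
22 | 11-nor-iridoid lactol, 1β-OH (key-step product) | O[C@@H]1OC=C[C@H]2C[C@@H]3O[Si](C(C)(C)C)(C(C)(C)C)OC[C@]3(O[Si](CC)(CC)CC)[C@@H]12 | intermediate
23 | (S)-3-methylpentanoic acid | CC[C@H](C)CC(=O)O | starting material
24 | 1β-O-[(S)-3-methylpentanoyl] 11-nor-iridoid | CC[C@H](C)CC(=O)O[C@@H]1OC=C[C@H]2C[C@@H]3O[Si](C(C)(C)C)(C(C)(C)C)OC[C@]3(O[Si](CC)(CC)CC)[C@@H]12 | intermediate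
25 | C4 (dimethyliminio)methyl enol ether chloride | CC[C@H](C)CC(=O)O[C@@H]1OC=C(C=[N+](C)C)[C@H]2C[C@@H]3O[Si](C(C)(C)C)(C(C)(C)C)OC[C@]3(O[Si](CC)(CC)CC)[C@@H]12.[Cl-] | intermediate (not isolated)
26 | C4-formyl enol ether | CC[C@H](C)CC(=O)O[C@@H]1OC=C(C=O)[C@H]2C[C@@H]3O[Si](C(C)(C)C)(C(C)(C)C)OC[C@]3(O[Si](CC)(CC)CC)[C@@H]12 | intermediate
27 | 7β,10-diol, 8-O-triethylsilyl, C4-formyl | CC[C@H](C)CC(=O)O[C@@H]1OC=C(C=O)[C@H]2C[C@H](O)[C@](O[Si](CC)(CC)CC)(CO)[C@@H]12 | intermediate
28 | p-coumaric acid | O=C(O)/C=C/c1ccc(O)cc1 | starting material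
29 | tert-butyldimethylsilyl (E)-4-(tert-butyldimethylsilyloxy)cinnamate | CC(C)(C)[Si](C)(C)OC(=O)/C=C/c1ccc(O[Si](C)(C)C(C)(C)C)cc1 | intermediate (not isolated)
30 | (E)-4-(tert-butyldimethylsilyloxy)cinnamic acid | O=C(O)/C=C/c1ccc(O[Si](C)(C)C(C)(C)C)cc1 | intermediate
31 | C10 silyl-protected coumarate, 8-O-triethylsilyl, C4-formyl | CC[C@H](C)CC(=O)O[C@@H]1OC=C(C=O)[C@H]2C[C@H](O)[C@](O[Si](CC)(CC)CC)(COC(=O)/C=C/c3ccc(O[Si](C)(C)C(C)(C)C)cc3)[C@@H]12 | intermediate
32 | 11-oxo analogue of the target | CC[C@H](C)CC(=O)O[C@@H]1OC=C(C=O)[C@H]2C[C@H](O)[C@](O)(COC(=O)/C=C/c3ccc(O)cc3)[C@@H]12 | intermediate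
33 | CNP0241834.1 | CC[C@H](C)CC(=O)O[C@@H]1OC=C(CO)[C@H]2C[C@H](O)[C@](O)(COC(=O)/C=C/c3ccc(O)cc3)[C@@H]12 | target

## Step count and risks

Total step count: 21.
Longest linear sequence: 20 steps (steps 1–17 and 19–21, from cycloocta-1,3-diene).

The three steps most likely to fail:

1. **Step 14.**
   - **What may go wrong:** ring closure may lag behind side reactions of the open dialdehyde (epimerisation at C9, β-elimination of the C8 silyloxy group), or it may stall at the hydrated stage.
   - **Fallback:** it sets out from 18 and comes back at 26. The aldehydes are trapped as acetals as soon as they form, and the enol ether is made by a separate elimination.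
   - Ozonolysis in CH2Cl2–MeOH with Me2S work-up, then HC(OMe)3 and pyridinium p-toluenesulfonate, should give the 1,3-di-O-methyl bis-acetal F1.
   - Me3SiOTf and i-Pr2NEt in CH2Cl2 at −20 °C remove methanol from the C3 acetal, the only one with an accessible neighbouring proton (at C4), to give the 1-O-methyl enol ether F2.
   - Formylation as in step 16 gives the 4-formyl 1-O-methyl acetal F3.
   - Because ring A is then a vinylogous ester, the C1 methyl acetal can be hydrolysed with dilute aqueous acid in THF to the 4-formyl lactol F4.
   - Steglich esterification of F4 with 23 gives 26.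

2. **Step 16.**
   - **What may go wrong:** the chloroiminium salt may attack the tertiary silyl ether (exchange for a formate), or the liberated HCl may ionise the acyl acetal before C4 is formylated.
   - **Fallback:** it sets out from 24 and comes back at 26. Electrophilic formylation is replaced by halogenation and cross-coupling.
   - N-Iodosuccinimide with catalytic AgNO3 in MeCN (iodination–elimination, as used for 2-iodoglycals) gives the 4-iodo enol ether F5.
   - Palladium-catalysed reductive carbonylation of F5 (Pd(PPh3)4, CO at 1 atm, slow addition of Bu3SnH, THF, 50 °C) gives aldehyde 26.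

3. **Step 6.**
   - **What may go wrong:** deprotonation may compete at the doubly activated (α-keto and allylic) H-9, which would lead to loss of regiocontrol and migration of the alkene into conjugation.
   - **Fallback:** it sets out from 7 and comes back at 11. Regiocontrol comes from hydrazone geometry rather than from relative C–H acidity (Shapiro reaction).
   - Condensation with 2,4,6-triisopropylbenzenesulfonyl hydrazide gives the (E)-trisylhydrazone F6, whose sulfonamide nitrogen lies syn to C7.
   - n-BuLi (2.1 equiv) in THF–TMEDA, −78 to 0 °C, lithiates syn at C7 and, after loss of sulfinate and nitrogen, gives the C8 vinyllithium F7.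
   - Trapping F7 with paraformaldehyde gives allylic alcohol 11 directly.

## Further compounds

F1 | step 14 | 1,3-di-O-methyl bis-acetal (C3 epimers) | CO[C@@H]1OC(OC)C[C@H]2C[C@@H]3O[Si](C(C)(C)C)(C(C)(C)C)OC[C@]3(O[Si](CC)(CC)CC)[C@@H]12
F2 | step 14 | 1-O-methyl enol ether | CO[C@@H]1OC=C[C@H]2C[C@@H]3O[Si](C(C)(C)C)(C(C)(C)C)OC[C@]3(O[Si](CC)(CC)CC)[C@@H]12
F3 | step 14 | 4-formyl 1-O-methyl acetal | CO[C@@H]1OC=C(C=O)[C@H]2C[C@@H]3O[Si](C(C)(C)C)(C(C)(C)C)OC[C@]3(O[Si](CC)(CC)CC)[C@@H]12
F4 | step 14 | 4-formyl lactol | O[C@@H]1OC=C(C=O)[C@H]2C[C@@H]3O[Si](C(C)(C)C)(C(C)(C)C)OC[C@]3(O[Si](CC)(CC)CC)[C@@H]12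
F5 | step 16 | 4-iodo enol ether | CC[C@H](C)CC(=O)O[C@@H]1OC=C(I)[C@H]2C[C@@H]3O[Si](C(C)(C)C)(C(C)(C)C)OC[C@]3(O[Si](CC)(CC)CC)[C@@H]12
F6 | step 6 | (E)-trisylhydrazone of 7 | C1=CC[C@H]2CC/C(=N\NS(=O)(=O)c3c(C(C)C)cc(C(C)C)cc3C(C)C)[C@@H]12
F7 | step 6 | C8 vinyllithium | C1=CC[C@H]2CC=C([Li])[C@@H]12
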